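## Analysis of the target

The target 25 is a eudesmane sesquiterpenoid diester on a trans-fused decalin: ring A is C1–C2–C3–C4–C5–C10 and ring B is C5–C6–C7–C8–C9–C10, with methyl C14 on C10, methyl C15 on C4 and an isopropenyl group (C11, C12, C13) on C7 (eudesmane numbering throughout; β is the face of C14, and eudesmane-type names below imply 5α-H and 10β-methyl). It has five stereocentres, 3S, 4R, 5R, 7S and 10R: C10 is quaternary, H-5 is α, the oxygens on C3 and C4 are both β (cis to each other, syn to C14), and the C7 hydroxyl is α with the isopropenyl group β. In the chair–chair form the C4 acetate is axial and 1,3-diaxial to C14, the C3 angelate is equatorial and the C7 hydroxyl is axial. The sensitive groups are the angelate (Z to E isomerisation under nucleophilic, basic or thermal stress), the tertiary acetate beside a cis secondary ester (acyl migration), the tertiary α-ketol C7(OH)–C8(=O) (α-ketol rearrangement) and the isopropenyl alkene, which must survive every oxidation. The hard points are the quaternary C10, the fully substituted C7 next to a ketone, a cis-diol on the more hindered β face of ring A with different esters on its tertiary and secondary oxygens, and three alkenes that must be addressed one at a time. The strategy rests on ring B: C7 carries a 2-propenyl group and neighbours the carbonyl carbon C8, so the ketol is the oxidised form of a C7=C8 alkene, and C7=C8 with C11=C12 is a 2-substituted 1,3-diene C8=C7–C11=C12. That diene is the signature product of an enyne metathesis between a methyl-capped alkyne C7≡C11–C13 and an alkene carbon C8, so ring B and the isopropenyl group can arise in one isomerisation of a monocyclic enyne.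

## Retrosynthetic reasoning

25 to 24: the O–Si bond at C7 is cut last. Masking this hydroxyl from the moment the ketol exists blocks α-ketol rearrangement and keeps it out of the acylation; the forward step must remove silicon without base so that neither ester moves.

24 to 21 + 22: the C3–O acyl bond. The angelate is the most fragile group and goes on last among the fragments; the acylation of hydroxy acetate 21 with acid 22 must avoid nucleophilic catalysts and strong base.

21 to 18: both ring A C–O bonds (C3–O, C4–O) are cut back to the C3=C4 alkene of 18. A direct osmylation would put the oxygens on the α face; the Woodward protocol delivers both to the face opposite the first electrophile, through 19 and 20, and leaves the acetyl group on the axial tertiary oxygen, where 25 carries it.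

18 to 16 + 17: the C4–C15 bond. Coupling a methyl group onto alkenyl triflate 16 fixes the alkene at C3=C4, which addition–dehydration at a C4 ketone would not; the reaction with 17 must leave the C8 ketone alone.

16 to 15 to 14 to 13: the silyl ether, the C8 carbonyl and the C7–O/C8–O bonds go back to the C7=C8 alkene of diene 13. Ring B is oxidised while ring A is an enol triflate for two reasons: the triflate alkene is electron-poor and inert to osmylation, and the enolisation at C4 is then done while C4 is the only carbonyl present. The forward steps must pick the ring alkene over the isopropenyl alkene and the α face over the β face.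

13 to 11: the enol triflate goes back to the C4 ketone through enolate 12; deprotonation must occur at C3, not at the ring-fusion C5.

11 to 10 (key disconnection): C7=C8 (closing ring B) and C11=C12 are cut together, giving enyne 10, an isomer of 11. No other cut makes a ring and the isopropenyl group in one step from so simple a precursor. No stereocentre is formed, so the step can fail only on reactivity and mode of closure.

10 to 7 + 8: the C5–C6 bond, by alkylation of enolate 9 released from silyl enol ether 7, so the enolate position is defined. C5 is set here against a weak bias, because C10 carries methyl and allyl. It stays correctable after ring closure, where C14 stands perpendicular to the C4=C5 enolate (see the assessment at the end).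

7 to 4 + 5: the C10–C14 bond, by catalytic asymmetric conjugate addition. This is the only step that introduces absolute configuration; enolate 6 is captured on oxygen to carry its regiochemistry forward.

4 to 1 + 2: the C10–C9 bond, by addition to a vinylogous ester with carbonyl transposition.

## Alternatives that were turned down

Alternative 1: Both rings by an intramolecular Diels–Alder reaction.
- Disconnection: C1–C2 and C5–C10 of bicyclic ketone A1 (Δ3-octalin with C14, C15, an 8α-silyloxy group and a C9 ketone) are cut to give open-chain trienone A2. In A2 the methacryloyl alkene C1=C10 is the dienophile and the (E)-diene C2=C3–C4=C5 is tethered through C6–C9.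
- Forward key step: heat or Lewis-acid activation closes rings A and B at once and leaves C3=C4.
- For it: two rings, C5, C10 and the C3=C4 alkene with C15 in one step. On ring A this is stronger than the chosen route, which needs a triflation and a methyl coupling to reach the same alkene.
- Against it: the trans fusion depends on the endo/exo preference of a trienone whose activating carbonyl lies inside the tether, which is rarely decisive. Absolute configuration must be relayed from the single C8 stereocentre through a flexible chain. Ring B arrives with the wrong pattern: a C9 carbonyl to delete, C8 at the alcohol level and C7 bare.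
- Comparison: the quaternary C7 would still have to be built beside a ketone that can also enolise towards C9. The chosen metathesis makes fewer bonds per step but puts C7=C8 and the isopropenyl group exactly where the ketol needs them, so what follows is functional-group work only.

Alternative 2: Ring B by a catalytic asymmetric Diels–Alder reaction.
- Disconnection: C5–C6 and C9–C10 of cyclohexene A3 are cut to give (E)-enal A4 and silyloxydiene A5.
- Forward key step: a chiral cationic oxazaborolidine binds the formyl group of A4 and A5 adds across C5=C10. A3 forms with the acetyl arm (C4, C15) and the formyl arm (C1) trans and an enol silane at C7=C8.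
- For it: the C5/C10 relationship is fixed stereospecifically by alkene geometry and the absolute configuration by the catalyst. This is clearly stronger than the chosen route, where C5 is set in an alkylation with a weak facial bias.
- Against it: ring A must still be annulated by bringing in C2 and C3 and creating C3 and C4. C1 arrives as an aldehyde and must be reduced to a methylene. The isopropenyl group and the C8 oxygen are still missing, and two carbonyls and an enol silane must be told apart throughout.
- Comparison: a better stereochemical start, but more C–C bond formation after the key step. In the chosen route every skeletal carbon except C15 is in place after step 4.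

Alternative 3: Biomimetic transannular cyclisation.
- Disconnection: the C5–C10 bond of dienone A6 is cut to give the ten-membered epoxide A7, the 1,10-monoepoxide of the achiral macrocyclic trienone A8.
- Forward key step: a Lewis acid opens the epoxide at tertiary C10, C5 of the (E)-C4=C5 alkene attacks across the ring, and the C4 cation loses a C3 proton.
- For it: by far the shortest path, and stronger than the chosen route in step count. All fifteen carbons are present, the trans fusion comes from a chair-like transannular transition state, C3=C4 with C15 is formed, and the ring B enone is one deconjugative hydroxylation from the ketol.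
- Against it: A8 is achiral, so a single enantiomer of 25 needs an enantio- and site-selective epoxidation of one of three alkenes in a mobile ring. The cation partitions between loss of a C3 proton, loss of a C15 proton and capture by nucleophiles. The C1 hydroxyl of A6 must be removed, and supply rests on a natural isolate.
- Comparison: the chosen route is longer but introduces absolute configuration in a catalytic C–C bond formation and makes every later bond at a defined position.

Key step: step 4

Assumption: the phosphoramidite enantiomer in step 2 is the one that gives the (R) quaternary centre, its sense of induction being assigned by analogy with other 3-alkylcyclohexenones.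

## Route

Step 1
Reactants: 1 3-ethoxycyclohex-2-en-1-one; 2 allylmagnesium bromide
Product: 4 3-allylcyclohex-2-en-1-one, via magnesium alkoxide 3 (not isolated)
Conditions: THF, 0 °C; then 1 M HCl, 0 °C, short contact
Reagents that add atoms: allylmagnesium bromide (2), C=CC[Mg]Br; water, O
Why: 1,2-Addition of the Grignard reagent to the vinylogous ester, then acid hydrolysis of the enol ether with loss of water, transposes the carbonyl (Stork–Danheiser sequence); cold dilute acid and a short contact time keep the skipped allyl alkene out of conjugation.

Step 2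
Reactants: 4 3-allylcyclohex-2-en-1-one; 5 trimethylaluminium
Product: 7 (R)-[(3-allyl-3-methylcyclohex-1-en-1-yl)oxy]trimethylsilane, via dimethylaluminium enolate 6 (not isolated)
Conditions: Cu(O2CC4H3S) (copper thiophene-2-carboxylate, 2 mol %), chiral biphenol-derived phosphoramidite (4 mol %), Me3Al, Et2O, −30 °C; then Me3SiOTf, −30 → 0 °C; Et3N, non-aqueous work-up
Reagents that add atoms: trimethylaluminium (5), C[Al](C)C; trimethylsilyl trifluoromethanesulfonate, C[Si](C)(C)OS(=O)(=O)C(F)(F)F
Why: Copper-catalysed asymmetric conjugate addition of a trialkylaluminium to a β-substituted cyclohexenone builds the quaternary C10, the chiral monovalent copper–phosphoramidite complex choosing the enone face. O-Silylation of the aluminium enolate stores the enolate regiochemistry (C4=C5) in an isolable silyl enol ether.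

Step 3
Reactants: 7 (R)-[(3-allyl-3-methylcyclohex-1-en-1-yl)oxy]trimethylsilane; 8 1-bromobut-2-yne
Product: 10 (2R,3R)-3-allyl-2-(but-2-yn-1-yl)-3-methylcyclohexan-1-one, via lithium enolate 9 (not isolated)
Conditions: MeLi, THF, 0 → 20 °C; then DMPU, 8, −78 → −20 °C
Reagents that add atoms: 1-bromobut-2-yne (8), CC#CCBr
Why: Methyllithium cleaves the O–Si bond and releases the lithium enolate with its double bond fixed at C4=C5 (regiospecific enolate generation from a silyl enol ether), which is C-alkylated by the primary propargylic bromide in an SN2 reaction. C5 is set here: the electrophile enters axially, anti to the C10 substituent that stands perpendicular to the enolate, and the larger allyl arm should take that place, putting the butynyl group trans to allyl. The preference is expected to be modest because C10 offers only methyl against allyl, so the C5 epimer (F2) is separated by chromatography or salvaged as set out at the end.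

Step 4
Reactants: 10 (2R,3R)-3-allyl-2-(but-2-yn-1-yl)-3-methylcyclohexan-1-one
Product: 11 (4aR,8aR)-4a-methyl-7-(prop-1-en-2-yl)-3,4,4a,5,8,8a-hexahydronaphthalen-1(2H)-one
Conditions: RuCl2(=CHPh)(PCy3)(H2IMes) (second-generation Grubbs catalyst, 5 mol %), ethylene (1 atm), toluene (0.01 M), 80 °C
Reagents that add atoms: none
Why: This is a ring-closing enyne metathesis of a 1,7-enyne with a methyl-capped alkyne; the closest known reaction type is the ruthenium-carbene cyclisation of 1,7-enynes to 1-alkenylcyclohexenes under ethylene. The ruthenium methylidene loads on the terminal alkene of the allyl arm to give an alkylidene at C8, which adds across the tethered alkyne through a ruthenacyclobutene so that C8 bonds to C7 and the metal moves to C11. Ring B closes in the exo mode (the six-membered ring takes in C7 only and C11 stays outside); the endo mode would give a seven-membered ring and is disfavoured by ring size. The vinylcarbene on C11 then takes a methylene from ethylene or from a second substrate alkene and releases the diene, so C11=C12 and the isopropenyl group arise in the same event and the methyl cap becomes C13; the net change is an isomerisation. No stereocentre is formed, and the neutral conditions leave the epimerisable C5–H untouched. The step needs alkene-first initiation and exo closure to win over intermolecular ethylene–alkyne metathesis; the unhindered monosubstituted alkene, the slower internal alkyne, the two arms held gauche on adjacent ring carbons by the quaternary C10, and dilution secure this. The ketone is tolerated, and the 1,1-disubstituted terminus of the product diene is too hindered for secondary metathesis.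

Step 5
Reactants: 11 (4aR,8aR)-4a-methyl-7-(prop-1-en-2-yl)-3,4,4a,5,8,8a-hexahydronaphthalen-1(2H)-one
Product: 13 (4aR,8aR)-4a-methyl-7-(prop-1-en-2-yl)-3,4,4a,5,8,8a-hexahydronaphthalen-1-yl trifluoromethanesulfonate, via potassium enolate 12 (not isolated)
Conditions: KN(SiMe3)2, THF, −78 °C; then PhNTf2, −78 → 0 °C
Reagents that add atoms: N-phenylbis(trifluoromethanesulfonimide), O=S(=O)(N(c1ccccc1)S(=O)(=O)C(F)(F)F)C(F)(F)F
Why: The bulky amide removes a C3 proton under kinetic control rather than the hindered ring-fusion C5–H, and the enolate is sulfonylated on oxygen (enol triflate formation). C5 is not touched, and the triflate serves as an electron-poor, masked form of the later C3=C4 alkene.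

Step 6
Reactants: 13 (4aR,8aR)-4a-methyl-7-(prop-1-en-2-yl)-3,4,4a,5,8,8a-hexahydronaphthalen-1-yl trifluoromethanesulfonate
Product: 14 (4aR,6S,7S,8aR)-6,7-dihydroxy-4a-methyl-7-(prop-1-en-2-yl)-3,4,4a,5,6,7,8,8a-octahydronaphthalen-1-yl trifluoromethanesulfonate (the 7α,8α-diol)
Conditions: OsO4 (2 mol %), 4-methylmorpholine N-oxide (1.1 equiv), acetone/H2O, 0 → 20 °C
Reagents that add atoms: 4-methylmorpholine N-oxide, C[N+]1([O-])CCOCC1; water, O
Why: Catalytic syn-dihydroxylation with an amine N-oxide as reoxidant; the enol triflate alkene is too electron-poor to react, and of the two diene alkenes the trisubstituted ring alkene C7=C8 is the more electron-rich, while the limited oxidant protects the remaining isopropenyl group. Osmium adds from the α face because axial C14 is syn-axial to C8 on the β face, which sets C7 (α-OH, β-isopropenyl).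

Step 7
Reactants: 14 (the 7α,8α-diol)
Product: 15 (4aR,7S,8aR)-7-hydroxy-4a-methyl-6-oxo-7-(prop-1-en-2-yl)-3,4,4a,5,6,7,8,8a-octahydronaphthalen-1-yl trifluoromethanesulfonate
Conditions: SO3·pyridine, DMSO, Et3N, CH2Cl2, 0 → 20 °C
Reagents that add atoms: none
Why: Parikh–Doering oxidation converts the secondary C8 carbinol into the ketone; the tertiary C7 hydroxyl cannot be oxidised, and activated DMSO does not cleave the glycol C–C bond.

Step 8
Reactants: 15 (the C7 ketol enol triflate)
Product: 16 (4aR,7S,8aR)-4a-methyl-6-oxo-7-(prop-1-en-2-yl)-7-(triethylsilyloxy)-3,4,4a,5,6,7,8,8a-octahydronaphthalen-1-yl trifluoromethanesulfonate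
Conditions: Et3SiOTf, 2,6-lutidine, CH2Cl2, −78 → 0 °C
Reagents that add atoms: triethylsilyl trifluoromethanesulfonate, CC[Si](CC)(CC)OS(=O)(=O)C(F)(F)F
Why: Silylation of a hindered tertiary alcohol with a silyl triflate and a hindered pyridine base; the silyl ether blocks α-ketol rearrangement (ring contraction to a conjugated enone is open to the free ketol) and keeps this oxygen out of the later acylation.

Step 9
Reactants: 16 (the silylated ketol enol triflate); 17 methylzinc chloride
Product: 18 (3S,4aR,8aR)-5,8a-dimethyl-3-(prop-1-en-2-yl)-3-(triethylsilyloxy)-3,4,4a,7,8,8a-hexahydronaphthalen-2(1H)-one (7α-triethylsilyloxy-eudesma-3,11-dien-8-one)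
Conditions: Pd(PPh3)4 (5 mol %), MeZnCl, THF, 20 → 45 °C
Reagents that add atoms: methylzinc chloride (17), C[Zn]Cl
Why: Negishi coupling: zerovalent palladium inserts into the C4–O bond of the alkenyl triflate, methyl is transferred from zinc and reductive elimination installs C15 with the alkene fixed at C3=C4. The organozinc does not add to the hindered C8 ketone, and the allylic silyl ether is not ionised.

Step 10
Reactants: 18 (7α-triethylsilyloxy-eudesma-3,11-dien-8-one)
Product: 21 4β-acetoxy-3β-hydroxy-7α-(triethylsilyloxy)eudesm-11-en-8-one, via iodo acetate 19 (not isolated), via acetoxonium ion 20 (not isolated)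
Conditions: I2 (1.05 equiv), AgOAc (2.2 equiv), AcOH, 20 °C, dark; then AcOH/H2O, 20 → 45 °C
Reagents that add atoms: silver acetate, CC(=O)[O-].[Ag+]; water, O
Why: Woodward cis-hydroxylation (the wet Prévost reaction): the iodonium ion forms on the open α face of the electron-rich C3=C4 alkene and acetate opens it at tertiary C4 from the β face (Markovnikov and trans-diaxial), giving 19. Silver-assisted backside displacement of the axial 3α-iodide by the acetate carbonyl oxygen gives the β-fused acetoxonium ion 20; water adds to its central carbon and the orthoacid collapses to the axial ester and equatorial alcohol, so both oxygens end on the β face and the acetyl group stays on O4. The isopropenyl alkene is less nucleophilic (1,1-disubstituted, next to the silyloxy-bearing quaternary C7 and the ketone) and should be spared by one equivalent of iodine.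

Step 11
Reactants: 21 4β-acetoxy-3β-hydroxy-7α-(triethylsilyloxy)eudesm-11-en-8-one; 22 angelic acid
Product: 24 4β-acetoxy-3β-[(Z)-2-methylbut-2-enoyloxy]-7α-(triethylsilyloxy)eudesm-11-en-8-one, via mixed anhydride 23 (not isolated)
Conditions: 22, 2,4,6-Cl3C6H2COCl, Et3N, toluene, 20 °C; then 21, toluene, 75 °C
Reagents that add atoms: angelic acid (22), C/C=C(/C)C(=O)O
Why: Yamaguchi-type esterification without a nucleophilic catalyst: the equatorial secondary 3β-hydroxyl attacks the less hindered angeloyl carbonyl of the mixed anhydride. Leaving out 4-aminopyridine catalysts and alkoxide bases avoids Z to E isomerisation and limits acetate migration; the tertiary acetate and silyl ether are inert.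

Step 12
Reactants: 24 (the 7-O-triethylsilyl ether of the target)
Product: 25 4β-acetoxy-3β-angeloyloxy-7α-hydroxyeudesm-11-en-8-one [(1R,2S,4aR,7S,8aR)-1-acetoxy-7-hydroxy-1,4a-dimethyl-6-oxo-7-(prop-1-en-2-yl)decahydronaphthalen-2-yl (Z)-2-methylbut-2-enoate]
Conditions: HF·pyridine, pyridine/THF, 0 → 20 °C
Reagents that add atoms: none
Why: Fluoride-driven cleavage of the Si–O bond under buffered, weakly acidic conditions; no base is present, so the esters do not migrate, the angelate does not isomerise and the ketol does not rearrange.

## Compound list

1 | 3-ethoxycyclohex-2-en-1-one | CCOC1=CC(=O)CCC1 | starting material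
2 | allylmagnesium bromide | C=CC[Mg]Br | starting material
3 | bromomagnesium 1-allyl-3-ethoxycyclohex-2-en-1-olate | CCOC1=CC(O[Mg]Br)(CC=C)CCC1 | intermediate (not isolated)
4 | 3-allylcyclohex-2-en-1-one | C=CCC1=CC(=O)CCC1 | intermediate
5 | trimethylaluminium | C[Al](C)C | starting material
6 | dimethylaluminium (R)-3-allyl-3-methylcyclohex-1-en-1-olate | C[Al](C)OC1=C[C@@](C)(CC=C)CCC1 | intermediate (not isolated)
7 | (R)-[(3-allyl-3-methylcyclohex-1-en-1-yl)oxy]trimethylsilane | C[Si](C)(C)OC1=C[C@@](C)(CC=C)CCC1 | intermediate
8 | 1-bromobut-2-yne | CC#CCBr | starting material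
9 | lithium (R)-3-allyl-3-methylcyclohex-1-en-1-olate | [Li]OC1=C[C@@](C)(CC=C)CCC1 | intermediate (not isolated)
10 | (2R,3R)-3-allyl-2-(but-2-yn-1-yl)-3-methylcyclohexan-1-one | CC#CC[C@H]1C(=O)CCC[C@]1(C)CC=C | intermediate
11 | (4aR,8aR)-4a-methyl-7-(prop-1-en-2-yl)-3,4,4a,5,8,8a-hexahydronaphthalen-1(2H)-one (15-nor-eudesma-7,11-dien-4-one) | C=C(C)C1=CC[C@@]2(C)CCCC(=O)[C@@H]2C1 | intermediate
12 | potassium (4aR,8aR)-4a-methyl-7-(prop-1-en-2-yl)-3,4,4a,5,8,8a-hexahydronaphthalen-1-olate | C=C(C)C1=CC[C@@]2(C)CCC=C([O-])[C@@H]2C1.[K+] | intermediate (not isolated)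
13 | (4aR,8aR)-4a-methyl-7-(prop-1-en-2-yl)-3,4,4a,5,8,8a-hexahydronaphthalen-1-yl trifluoromethanesulfonate | C=C(C)C1=CC[C@@]2(C)CCC=C(OS(=O)(=O)C(F)(F)F)[C@@H]2C1 | intermediate
14 | (4aR,6S,7S,8aR)-6,7-dihydroxy-4a-methyl-7-(prop-1-en-2-yl)-3,4,4a,5,6,7,8,8a-octahydronaphthalen-1-yl trifluoromethanesulfonate (7α,8α-diol) | C=C(C)[C@@]1(O)C[C@H]2C(OS(=O)(=O)C(F)(F)F)=CCC[C@]2(C)C[C@@H]1O | intermediate
15 | (4aR,7S,8aR)-7-hydroxy-4a-methyl-6-oxo-7-(prop-1-en-2-yl)-3,4,4a,5,6,7,8,8a-octahydronaphthalen-1-yl trifluoromethanesulfonate | C=C(C)[C@@]1(O)C[C@H]2C(OS(=O)(=O)C(F)(F)F)=CCC[C@]2(C)CC1=O | intermediate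
16 | (4aR,7S,8aR)-4a-methyl-6-oxo-7-(prop-1-en-2-yl)-7-(triethylsilyloxy)-3,4,4a,5,6,7,8,8a-octahydronaphthalen-1-yl trifluoromethanesulfonate | C=C(C)[C@@]1(O[Si](CC)(CC)CC)C[C@H]2C(OS(=O)(=O)C(F)(F)F)=CCC[C@]2(C)CC1=O | intermediate
17 | methylzinc chloride | C[Zn]Cl | starting material
18 | (3S,4aR,8aR)-5,8a-dimethyl-3-(prop-1-en-2-yl)-3-(triethylsilyloxy)-3,4,4a,7,8,8a-hexahydronaphthalen-2(1H)-one (7α-triethylsilyloxy-eudesma-3,11-dien-8-one) | C=C(C)[C@@]1(O[Si](CC)(CC)CC)C[C@H]2C(C)=CCC[C@]2(C)CC1=O | intermediate
19 | 4β-acetoxy-3α-iodo-7α-(triethylsilyloxy)eudesm-11-en-8-one | C=C(C)[C@@]1(O[Si](CC)(CC)CC)C[C@H]2[C@@](C)(OC(C)=O)[C@H](I)CC[C@]2(C)CC1=O | intermediate (not isolated)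
20 | 3β,4β-(2-methyl-1,3-dioxolan-2-ylium-4,5-diyl) cation derived from 19 (β-fused acetoxonium ion) | C=C(C)[C@@]1(O[Si](CC)(CC)CC)C[C@H]2[C@@]3(C)OC(C)=[O+][C@H]3CC[C@]2(C)CC1=O | intermediate (not isolated)
21 | 4β-acetoxy-3β-hydroxy-7α-(triethylsilyloxy)eudesm-11-en-8-one | C=C(C)[C@@]1(O[Si](CC)(CC)CC)C[C@H]2[C@@](C)(OC(C)=O)[C@@H](O)CC[C@]2(C)CC1=O | intermediate
22 | angelic acid [(Z)-2-methylbut-2-enoic acid] | C/C=C(/C)C(=O)O | starting material
23 | (Z)-2-methylbut-2-enoic 2,4,6-trichlorobenzoic anhydride | C/C=C(/C)C(=O)OC(=O)c1c(Cl)cc(Cl)cc1Cl | intermediate (not isolated)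
24 | 4β-acetoxy-3β-[(Z)-2-methylbut-2-enoyloxy]-7α-(triethylsilyloxy)eudesm-11-en-8-one | C=C(C)[C@@]1(O[Si](CC)(CC)CC)C[C@H]2[C@@](C)(OC(C)=O)[C@@H](OC(=O)/C(C)=C\C)CC[C@]2(C)CC1=O | intermediate
25 | 4β-acetoxy-3β-angeloyloxy-7α-hydroxyeudesm-11-en-8-one, (3S,4R,5R,7S,10R) | C=C(C)[C@@]1(O)C[C@@H]2[C@](C)(CC[C@H](OC(=O)/C(C)=C\C)[C@]2(C)OC(C)=O)CC1=O | target

## Step count and least certain steps

Total step count: 12. Longest linear sequence: 12 steps (1 to 25; the route is fully linear).

Step 4 (key step). The likely failure is intermolecular ethylene–alkyne metathesis outrunning ring closure, or slow engagement of the internal alkyne by the alkylidene formed at the neopentyl-type allyl arm; endo closure to a seven-membered ring is a lesser concern. The fallback separates the two events and sets out from 10. The alkyne is first converted on purpose, by cross-enyne metathesis under a higher ethylene pressure, into (2R,3R)-3-allyl-3-methyl-2-(3-methyl-2-methylidenebut-3-en-1-yl)cyclohexan-1-one F1. Ring B is then closed by ordinary olefin ring-closing metathesis between the allyl alkene and the C7 methylidene of F1, six-membered closure being preferred over seven. This returns to the route at 11.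

Step 3. The likely failure is poor facial discrimination in the alkylation, because the neighbouring quaternary carbon presents methyl against allyl; proton transfer leading to alkylation at C3 is a second risk. Simple base equilibration of 11 is not relied on, since the two sp2 centres in each ring remove most of the gauche interactions that normally disfavour a cis-decalone, so the trans/cis energy gap should be small. The fallback sets C5 after ring closure by kinetic protonation and sets out from 7. The epimer (2S,3R)-3-allyl-2-(but-2-yn-1-yl)-3-methylcyclohexan-1-one F2, formed beside 10, is cyclised under the step 4 conditions to the cis-fused (4aR,8aS)-4a-methyl-7-(prop-1-en-2-yl)-3,4,4a,5,8,8a-hexahydronaphthalen-1(2H)-one F3. F3, alone or mixed with 11, is silylated under equilibrating conditions (Me3SiCl, NaI, Et3N, MeCN) to the tetrasubstituted silyl enol ether trimethyl{[(4aR)-4a-methyl-7-(prop-1-en-2-yl)-2,3,4,4a,5,8-hexahydronaphthalen-1-yl]oxy}silane F4, in which C5 is no longer a stereocentre. Methyllithium converts F4 into the lithium enolate lithium (4aR)-4a-methyl-7-(prop-1-en-2-yl)-2,3,4,4a,5,8-hexahydronaphthalen-1-olate F5. Inverse quench of F5 into acetic acid in THF at −78 °C should protonate C5 from the α face, anti to C14, which stands perpendicular to the enolate plane. This returns to the route at 11.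

Step 6. The likely failure is osmylation at the isopropenyl alkene instead of the ring alkene, or over-oxidation to a tetraol, because the electronic difference between the two diene alkenes is modest. The fallback uses an electrophile with a stronger preference for the more substituted alkene and sets out from 11. Buffered peracid epoxidation (mCPBA, NaHCO3) from the α face should give the 7α,8α-epoxide (15-nor-7α,8α-epoxyeudesm-11-en-4-one) F6. A zerovalent palladium catalyst (Pd2(dba)3·CHCl3, P(OiPr)3) under CO2 converts the vinyl epoxide with net retention, by double inversion through the π-allyl complex, into the cis cyclic carbonate (15-nor-7α,8α-carbonyldioxyeudesm-11-en-4-one) F7. Triflation as in step 5 gives the carbonate enol triflate F8, and methanolysis (K2CO3, MeOH) of F8 returns to the route at 14.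

Step 10. The likely failures are iodonium formation at the isopropenyl alkene, drift of the acetyl group to O3 in the acidic medium, and partial loss of the silyl group. The fallback builds the two C–O bonds separately and sets out from 18. Epoxidation of the trisubstituted alkene from the α face gives 3α,4α-epoxy-7α-(triethylsilyloxy)eudesm-11-en-8-one F9. Acetolysis opens F9 trans-diaxially at tertiary C4 to 4β-acetoxy-3α-hydroxy-7α-(triethylsilyloxy)eudesm-11-en-8-one F10. Oxidation gives the ketone 4β-acetoxy-7α-(triethylsilyloxy)eudesm-11-ene-3,8-dione F11. Reduction with NaBH4 and CeCl3 at −78 °C should deliver hydride axially from the α face to the more accessible, acetoxy-activated C3 carbonyl. This returns to the route at 21.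

Step 11. The likely failures are migration of the acetyl group from O4 to the free O3 before acylation, Z to E isomerisation of the angeloyl unit, and slow acylation beside the quaternary C4. The fallback reverses the order of the two acylations and sets out from 21. Methanolysis (K2CO3, MeOH) gives the diol 3β,4β-dihydroxy-7α-(triethylsilyloxy)eudesm-11-en-8-one F12. Angeloylation under the step 11 conditions, now with nothing to migrate, gives 3β-[(Z)-2-methylbut-2-enoyloxy]-4β-hydroxy-7α-(triethylsilyloxy)eudesm-11-en-8-one F13. The tertiary hydroxyl of F13 is then acetylated under Lewis-acid catalysis (Ac2O, catalytic Me3SiOTf, CH2Cl2, −20 °C). This returns to the route at 24.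

## Further compounds

F1 | step 4 | (2R,3R)-3-allyl-3-methyl-2-(3-methyl-2-methylidenebut-3-en-1-yl)cyclohexan-1-one | C=C(C)C(=C)C[C@H]1C(=O)CCC[C@]1(C)CC=C
F2 | step 3 | (2S,3R)-3-allyl-2-(but-2-yn-1-yl)-3-methylcyclohexan-1-one | CC#CC[C@@H]1C(=O)CCC[C@]1(C)CC=C
F3 | step 3 | (4aR,8aS)-4a-methyl-7-(prop-1-en-2-yl)-3,4,4a,5,8,8a-hexahydronaphthalen-1(2H)-one (cis-fused) | C=C(C)C1=CC[C@@]2(C)CCCC(=O)[C@H]2C1
F4 | step 3 | trimethyl{[(4aR)-4a-methyl-7-(prop-1-en-2-yl)-2,3,4,4a,5,8-hexahydronaphthalen-1-yl]oxy}silane | C=C(C)C1=CC[C@@]2(C)CCCC(O[Si](C)(C)C)=C2C1
F5 | step 3 | lithium (4aR)-4a-methyl-7-(prop-1-en-2-yl)-2,3,4,4a,5,8-hexahydronaphthalen-1-olate | C=C(C)C1=CC[C@@]2(C)CCCC(O[Li])=C2C1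
F6 | step 6 | 15-nor-7α,8α-epoxyeudesm-11-en-4-one | C=C(C)[C@]12O[C@H]1C[C@@]3(C)CCCC(=O)[C@@H]3C2
F7 | step 6 | 15-nor-7α,8α-carbonyldioxyeudesm-11-en-4-one (cis cyclic carbonate) | C=C(C)[C@]12OC(=O)O[C@H]1C[C@@]3(C)CCCC(=O)[C@@H]3C2
F8 | step 6 | 15-nor-7α,8α-carbonyldioxyeudesma-3,11-dien-4-yl trifluoromethanesulfonate | C=C(C)[C@]12OC(=O)O[C@H]1C[C@@]3(C)CCC=C(OS(=O)(=O)C(F)(F)F)[C@@H]3C2
F9 | step 10 | 3α,4α-epoxy-7α-(triethylsilyloxy)eudesm-11-en-8-one | C=C(C)[C@@]1(O[Si](CC)(CC)CC)C[C@H]2[C@]3(C)O[C@@H]3CC[C@]2(C)CC1=O
F10 | step 10 | 4β-acetoxy-3α-hydroxy-7α-(triethylsilyloxy)eudesm-11-en-8-one | C=C(C)[C@@]1(O[Si](CC)(CC)CC)C[C@H]2[C@@](C)(OC(C)=O)[C@H](O)CC[C@]2(C)CC1=O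
F11 | step 10 | 4β-acetoxy-7α-(triethylsilyloxy)eudesm-11-ene-3,8-dione | C=C(C)[C@@]1(O[Si](CC)(CC)CC)C[C@H]2[C@@](C)(OC(C)=O)C(=O)CC[C@]2(C)CC1=O
F12 | step 11 | 3β,4β-dihydroxy-7α-(triethylsilyloxy)eudesm-11-en-8-one | C=C(C)[C@@]1(O[Si](CC)(CC)CC)C[C@H]2[C@@](C)(O)[C@@H](O)CC[C@]2(C)CC1=O
F13 | step 11 | 3β-[(Z)-2-methylbut-2-enoyloxy]-4β-hydroxy-7α-(triethylsilyloxy)eudesm-11-en-8-one | C=C(C)[C@@]1(O[Si](CC)(CC)CC)C[C@H]2[C@@](C)(O)[C@@H](OC(=O)/C(C)=C\C)CC[C@]2(C)CC1=O
A1 | alternative 1 | 8α-(tert-butyldimethylsilyloxy)-11,12,13-trinoreudesm-3-en-9-one | C1C[C@@H]2[C@](C)(CCC=C2C)C(=O)[C@@H]1O[Si](C)(C)C(C)(C)C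
A2 | alternative 1 | (7E)-4-(tert-butyldimethylsilyloxy)-2,8-dimethyldeca-1,7,9-trien-3-one, C4 configured as in A1 | C=C(C)C(=O)[C@H](O[Si](C)(C)C(C)(C)C)CC/C=C(\C)C=C
A3 | alternative 2 | trans-6-acetyl-1-methyl-4-(triisopropylsilyloxy)cyclohex-3-ene-1-carbaldehyde | CC(=O)[C@@H]1CC(O[Si](C(C)C)(C(C)C)C(C)C)=CC[C@@]1(C)C=O
A4 | alternative 2 | (E)-2-methyl-4-oxopent-2-enal | CC(=O)/C=C(\C)C=O
A5 | alternative 2 | 2-(triisopropylsilyloxy)buta-1,3-diene | C=CC(=C)O[Si](C(C)C)(C(C)C)C(C)C
A6 | alternative 3 | 1β-hydroxyeudesma-3,7(11)-dien-8-one | CC(C)=C1C[C@@H]2[C@](C)([C@H](O)CC=C2C)CC1=O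
A7 | alternative 3 | (4E)-1,10-epoxygermacra-4,7(11)-dien-8-one, enantiomer leading to A6 | O=C1C[C@@]2(C)O[C@@H]2CC/C(C)=C/CC1=C(C)C
A8 | alternative 3 | (1(10)E,4E)-germacra-1(10),4,7(11)-trien-8-one | O=C1C/C(C)=C/CC/C(C)=C/CC1=C(C)C
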